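## Retrosynthetic overview

1. Atom labels: ring A is the dienone ring (C8 hydroperoxy carbon, C9, C11 the CH, C12 ketone, C13 methyl-bearing, C14 vinyl-bearing); ring B is C5 (isopropenyl CH, C4 the isopropenyl carbon), C6, C7, C8, C9, C10 (quaternary, with a methyl and the C1–C2–C3 ester arm).
2. Target ⇒ ring A phenol (C12–OH) by phenol para-oxygenation at C8 with singlet oxygen; phenol ⇒ C14 chloride, C12 methyl ether and a C1–C2=C3 allyl group (vinyl Suzuki coupling, O-demethylation, hydroboration–oxidation–esterification).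
3. Key disconnection, C9–C10 and C1–C2 together: ring B closes by an enantioselective 6-exo Heck cyclization of a C9 aryl iodide onto one of two isopropenyl groups, and the alkylpalladium formed is trapped by a vinylboronate.
4. Feature used: the adjacent stereocentres C5 and C10 of ring B derive from one prochiral carbon bearing two identical isopropenyl groups (C5 keeps one; C10, its methyl and C1 are the other), so the precursor is achiral and one desymmetrizing step sets both centres.
5. Precursor ⇒ arylethyl iodide + methyl 3-methylbut-2-enoate (deconjugative α-alkylation, then ester → methyl ketone → methylene) ⇒ 3-chloro-2-methylanisole (formylation, directed iodination, one-carbon homologation). Ring order: ring A is the purchased benzene ring, ring B is formed in step 10, ring A is dearomatized last.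

Key step: step 10

Remark: compounds 14 to 17 carry one stereocentre and are made and used as racemates; it disappears in 18, which is achiral.
Assumption: which enantiomer of BINAP leads to the (1R,2R) series of 21 cannot be assigned with confidence in advance; the ligand is taken to be whichever one proves to give 21 in the cyclization.

## Route

Step 1
Reactants: 1 3-chloro-2-methylanisole
Product: 3 2-chloro-4-methoxy-3-methylbenzaldehyde, via α-chloro ether 2 (not isolated)
Conditions: Cl2CHOMe, TiCl4, CH2Cl2, 0 °C; then ice–water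
Reagents that add atoms: dichloromethyl methyl ether, COC(Cl)Cl; water, O
Why: Rieche formylation, in which the methoxy group directs the TiCl4-activated electrophile to its para position (the future C8) in preference to the ortho position, and hydrolysis of 2 on work-up releases the aldehyde.

Step 2
Reactants: 3 2-chloro-4-methoxy-3-methylbenzaldehyde
Product: 7 2-chloro-6-iodo-4-methoxy-3-methylbenzaldehyde, via lithium α-amino alkoxide 4 (not isolated), via aryllithium 5 (not isolated), via iodinated α-amino alkoxide 6 (not isolated)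
Conditions: LiN(Me)CH2CH2NMe2, THF, −20 °C; n-BuLi, −20 °C; I2, −78 °C to rt; aq. NH4Cl
Reagents that add atoms: iodine, [I][I]
Why: α-Amino alkoxide-directed ortho-lithiation of a benzaldehyde, in which the lithium amide adds to the aldehyde, protects it and turns it into a chelating director that steers n-BuLi to C9–H (the only free position ortho to it, the other being C14–Cl) in preference to the methoxy-flanked C11–H, and iodinolysis followed by collapse of the aminal on work-up gives the iodo aldehyde.

Step 3
Reactants: 7 2-chloro-6-iodo-4-methoxy-3-methylbenzaldehyde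
Product: 8 3-chloro-2-ethenyl-1-iodo-5-methoxy-4-methylbenzene
Conditions: Ph3PCH3Br, KOtBu, THF, 0 °C to rt
Reagents that add atoms: methyltriphenylphosphonium bromide, C[P+](c1ccccc1)(c1ccccc1)c1ccccc1.[Br-]
Why: Wittig methylenation with the small unstabilized ylide, which should react with the di-ortho-substituted aldehyde and leave both aryl halides untouched.

Step 4
Reactants: 8 3-chloro-2-ethenyl-1-iodo-5-methoxy-4-methylbenzene
Product: 10 2-(2-chloro-6-iodo-4-methoxy-3-methylphenyl)ethan-1-ol, via alkylborane 9 (not isolated)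
Conditions: 9-BBN, THF, 0 °C to rt; then NaOH, H2O2, 0 °C
Reagents that add atoms: hydrogen peroxide, OO
Why: Hydroboration–oxidation, in which 9-BBN places boron on the terminal carbon of the styrene (anti-Markovnikov) and alkaline peroxide converts C–B into C–OH without affecting the aryl iodide.

Step 5
Reactants: 10 2-(2-chloro-6-iodo-4-methoxy-3-methylphenyl)ethan-1-ol
Product: 11 3-chloro-1-iodo-2-(2-iodoethyl)-5-methoxy-4-methylbenzene
Conditions: I2, PPh3, imidazole, CH2Cl2, 0 °C to rt
Reagents that add atoms: iodine, [I][I]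
Why: Appel-type iodination of a primary alcohol through the alkoxyphosphonium salt and SN2 displacement by iodide.

Step 6
Reactants: 11 3-chloro-1-iodo-2-(2-iodoethyl)-5-methoxy-4-methylbenzene; 12 methyl 3-methylbut-2-enoate
Product: 14 methyl 2-[2-(2-chloro-6-iodo-4-methoxy-3-methylphenyl)ethyl]-3-methylbut-3-enoate (racemic), via lithium dienolate 13 (not isolated)
Conditions: LiN(i-Pr)2, THF–DMPU, −78 °C; then 11, −78 to −20 °C
Reagents that add atoms: none
Why: Deconjugative α-alkylation of an extended ester dienolate, in which γ-deprotonation of 12 gives 13 and this reacts with the primary iodide at its α-carbon under kinetic control, so that the double bond ends up as the first isopropenyl group; the twisted di-ortho-substituted aryl group should slow the competing E2 elimination.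

Step 7
Reactants: 14 methyl 2-[2-(2-chloro-6-iodo-4-methoxy-3-methylphenyl)ethyl]-3-methylbut-3-enoate
Product: 15 2-[2-(2-chloro-6-iodo-4-methoxy-3-methylphenyl)ethyl]-N-methoxy-N,3-dimethylbut-3-enamide
Conditions: MeNH(OMe)·HCl, AlMe3, CH2Cl2, 0 °C to reflux
Reagents that add atoms: N,O-dimethylhydroxylamine hydrochloride, CNOC.Cl
Why: Weinreb amide formation by aminolysis of the ester with the aluminium amide made from AlMe3 and the amine hydrochloride, a weakly basic reagent that should neither shift the β,γ-double bond nor touch the aryl iodide.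

Step 8
Reactants: 15 2-[2-(2-chloro-6-iodo-4-methoxy-3-methylphenyl)ethyl]-N-methoxy-N,3-dimethylbut-3-enamide
Product: 17 3-[2-(2-chloro-6-iodo-4-methoxy-3-methylphenyl)ethyl]-4-methylpent-4-en-2-one, via magnesium chelate 16 (not isolated)
Conditions: MeMgBr, THF, 0 °C; then aq. NH4Cl
Reagents that add atoms: methylmagnesium bromide, C[Mg]Br
Why: Weinreb ketone synthesis, in which the chelated tetrahedral adduct 16 survives until work-up so that only one methyl group is added, and MeMgBr does not exchange with the aryl iodide at 0 °C.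

Step 9
Reactants: 17 3-[2-(2-chloro-6-iodo-4-methoxy-3-methylphenyl)ethyl]-4-methylpent-4-en-2-one
Product: 18 3-chloro-1-iodo-5-methoxy-4-methyl-2-[4-methyl-3-(prop-1-en-2-yl)pent-4-en-1-yl]benzene
Conditions: Zn, CH2Br2, TiCl4, THF–CH2Cl2, 0 °C to rt
Reagents that add atoms: dibromomethane, BrCBr
Why: Lombardo methylenation, a non-basic carbonyl olefination that should convert the enolizable β,γ-unsaturated ketone into the second isopropenyl group without moving the existing double bond into conjugation, which makes the two alkenyl groups identical and the molecule achiral.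

Step 10
Reactants: 18 3-chloro-1-iodo-5-methoxy-4-methyl-2-[4-methyl-3-(prop-1-en-2-yl)pent-4-en-1-yl]benzene; 19 vinylboronic acid pinacol ester
Product: 21 (1R,2R)-5-chloro-7-methoxy-1,6-dimethyl-1-(prop-2-en-1-yl)-2-(prop-1-en-2-yl)-1,2,3,4-tetrahydronaphthalene, via neopentylpalladium complex 20 (not isolated)
Conditions: Pd(OAc)2, 2,2'-bis(diphenylphosphino)-1,1'-binaphthyl (BINAP, enantiomer selected for (1R,2R)-21), Ag3PO4, 19 (3 equiv), DMA–H2O, 80 °C
Reagents that add atoms: none
Why: Zerovalent palladium, formed from Pd(OAc)2 and BINAP, inserts into the C9–I bond (the C14–Cl bond is inert here), Ag3PO4 abstracts iodide, and the cationic arylpalladium adds syn across one isopropenyl group with the aryl carbon going to the internal alkene carbon, giving neopentylpalladium 20, which has no β-hydrogen and so persists until it transmetalates with 19 and reductively eliminates to form C1–C2. The closest known reaction type is the enantioselective intramolecular Heck cyclization that desymmetrizes a prochiral diene, run as a Heck–Suzuki (anion-capture) domino. Ring B closes in the 6-exo-trig mode through the C9–C10 bond, the 7-endo alternative being disfavoured for a 1,1-disubstituted alkene on this tether. C5 is fixed by which of the two enantiotopic isopropenyl groups the BINAP-bound cationic palladium accepts, and C10 by the alkene face, which is tied to the same choice because the tether adopts a chair-like transition state with the spectator isopropenyl pseudo-equatorial and the C10=C1 bond eclipsed with the in-plane C9–Pd bond, so that the new methyl ends up cis to the isopropenyl group and C1 trans to it. The step needs enantiotopic-group selectivity, 6-exo regioselectivity and capture that outruns side reactions; the achiral substrate with two identical alkenes, the tether length from C8 and the excess of 19 serve these needs, and the trans arrangement of C1–Pd and the remaining isopropenyl group prevents a second insertion.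

Step 11
Reactants: 21 (1R,2R)-5-chloro-7-methoxy-1,6-dimethyl-1-(prop-2-en-1-yl)-2-(prop-1-en-2-yl)-1,2,3,4-tetrahydronaphthalene
Product: 23 3-[(1R,2R)-5-chloro-7-methoxy-1,6-dimethyl-2-(prop-1-en-2-yl)-1,2,3,4-tetrahydronaphthalen-1-yl]propan-1-ol, via trialkylborane 22 (not isolated)
Conditions: Sia2BH (from BH3·THF, 2-methylbut-2-ene), THF, 0 °C; then NaOH, H2O2
Reagents that add atoms: hydrogen peroxide, OO
Why: Hydroboration–oxidation with a hindered dialkylborane, which should add to the monosubstituted allyl double bond (boron at C3) much faster than to the 1,1-disubstituted, sterically shielded isopropenyl group, so that only the allyl group becomes the primary alcohol.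

Step 12
Reactants: 23 3-[(1R,2R)-5-chloro-7-methoxy-1,6-dimethyl-2-(prop-1-en-2-yl)-1,2,3,4-tetrahydronaphthalen-1-yl]propan-1-ol
Product: 25 3-[(1R,2R)-5-chloro-7-methoxy-1,6-dimethyl-2-(prop-1-en-2-yl)-1,2,3,4-tetrahydronaphthalen-1-yl]propanoic acid, via aldehyde 24 (not isolated)
Conditions: 2,2,6,6-tetramethylpiperidin-1-oxyl (TEMPO, cat.), PhI(OAc)2, MeCN–H2O, rt
Reagents that add atoms: water, O
Why: Oxoammonium (TEMPO) oxidation of a primary alcohol through the aldehyde and its hydrate to the carboxylic acid, under which the isopropenyl group, the aryl chloride and the aryl methyl ether should be inert.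

Step 13
Reactants: 25 3-[(1R,2R)-5-chloro-7-methoxy-1,6-dimethyl-2-(prop-1-en-2-yl)-1,2,3,4-tetrahydronaphthalen-1-yl]propanoic acid
Product: 26 3-[(1R,2R)-5-chloro-7-hydroxy-1,6-dimethyl-2-(prop-1-en-2-yl)-1,2,3,4-tetrahydronaphthalen-1-yl]propanoic acid
Conditions: NaSEt, DMF, 130 °C; then aq. HCl
Reagents that add atoms: none
Why: Nucleophilic O-demethylation by SN2 attack of thiolate on the O-methyl carbon, a non-acidic method that spares the isopropenyl group and is placed before esterification (thiolate would cleave a methyl ester) and before the vinyl group is introduced.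

Step 14
Reactants: 26 3-[(1R,2R)-5-chloro-7-hydroxy-1,6-dimethyl-2-(prop-1-en-2-yl)-1,2,3,4-tetrahydronaphthalen-1-yl]propanoic acid; 19 vinylboronic acid pinacol ester
Product: 27 3-[(1R,2R)-5-ethenyl-7-hydroxy-1,6-dimethyl-2-(prop-1-en-2-yl)-1,2,3,4-tetrahydronaphthalen-1-yl]propanoic acid
Conditions: Pd(OAc)2, 2-dicyclohexylphosphino-2',6'-dimethoxybiphenyl (SPhos), K3PO4, 1,4-dioxane–H2O, 100 °C; then aq. HCl
Reagents that add atoms: none
Why: Suzuki–Miyaura coupling of an aryl chloride, for which the bulky electron-rich biarylphosphine enables oxidative addition at the di-ortho-substituted C14–Cl bond, the free phenol and carboxylic acid being tolerated as their potassium salts.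

Step 15
Reactants: 27 3-[(1R,2R)-5-ethenyl-7-hydroxy-1,6-dimethyl-2-(prop-1-en-2-yl)-1,2,3,4-tetrahydronaphthalen-1-yl]propanoic acid
Product: 28 methyl 3-[(1R,2R)-5-ethenyl-7-hydroxy-1,6-dimethyl-2-(prop-1-en-2-yl)-1,2,3,4-tetrahydronaphthalen-1-yl]propanoate
Conditions: MeI, KHCO3, DMF, rt
Reagents that add atoms: iodomethane, CI
Why: SN2 O-alkylation of the carboxylate, in which hydrogencarbonate deprotonates the acid but not the phenol, so that only the methyl ester should form.

Step 16
Reactants: 28 methyl 3-[(1R,2R)-5-ethenyl-7-hydroxy-1,6-dimethyl-2-(prop-1-en-2-yl)-1,2,3,4-tetrahydronaphthalen-1-yl]propanoate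
Product: 29 trigonochinene C
Conditions: O2, hν (visible light), 5,10,15,20-tetraphenylporphyrin (cat.), CH2Cl2–MeOH, −20 °C
Reagents that add atoms: dioxygen, O=O
Why: Photosensitized singlet-oxygen dearomatization of a para-alkylphenol to the 4-hydroperoxycyclohexa-2,5-dienone, in which the electron-rich phenol should react at C8 (para to the C12 hydroxyl) far faster than the isolated alkenes undergo ene reaction, and the C8 configuration is set by the substrate, oxygen being expected to enter on the ring face anti to the C10 ester arm, that is cis to the C10 methyl group.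

## Compound list

1 | 3-chloro-2-methylanisole | COc1cccc(Cl)c1C | starting material
2 | 2-chloro-1-[chloro(methoxy)methyl]-4-methoxy-3-methylbenzene (α-chloro ether, not isolated) | COc1ccc(C(Cl)OC)c(Cl)c1C | intermediate
3 | 2-chloro-4-methoxy-3-methylbenzaldehyde | COc1ccc(C=O)c(Cl)c1C | intermediate
4 | lithium α-amino alkoxide from 3 and LiN(Me)CH2CH2NMe2 (not isolated) | COc1ccc(C([O-])N(C)CCN(C)C)c(Cl)c1C.[Li+] | intermediate
5 | C9-lithiated α-amino alkoxide (aryllithium, not isolated) | COc1cc([Li])c(C([O-])N(C)CCN(C)C)c(Cl)c1C.[Li+] | intermediate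
6 | C9-iodinated α-amino alkoxide (not isolated) | COc1cc(I)c(C([O-])N(C)CCN(C)C)c(Cl)c1C.[Li+] | intermediate
7 | 2-chloro-6-iodo-4-methoxy-3-methylbenzaldehyde | COc1cc(I)c(C=O)c(Cl)c1C | intermediate
8 | 3-chloro-2-ethenyl-1-iodo-5-methoxy-4-methylbenzene | COc1cc(I)c(C=C)c(Cl)c1C | intermediate
9 | 9-[2-(2-chloro-6-iodo-4-methoxy-3-methylphenyl)ethyl]-9-borabicyclo[3.3.1]nonane (not isolated) | COc1cc(I)c(CCB2C3CCCC2CCC3)c(Cl)c1C | intermediate
10 | 2-(2-chloro-6-iodo-4-methoxy-3-methylphenyl)ethan-1-ol | COc1cc(I)c(CCO)c(Cl)c1C | intermediate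
11 | 3-chloro-1-iodo-2-(2-iodoethyl)-5-methoxy-4-methylbenzene | COc1cc(I)c(CCI)c(Cl)c1C | intermediate
12 | methyl 3-methylbut-2-enoate | COC(=O)C=C(C)C | starting material
13 | lithium 1-methoxy-3-methylbuta-1,3-dien-1-olate (not isolated) | [Li+].COC([O-])=CC(C)=C | intermediate
14 | methyl 2-[2-(2-chloro-6-iodo-4-methoxy-3-methylphenyl)ethyl]-3-methylbut-3-enoate (racemic) | COC(=O)C(CCc1c(I)cc(OC)c(C)c1Cl)C(C)=C | intermediate
15 | 2-[2-(2-chloro-6-iodo-4-methoxy-3-methylphenyl)ethyl]-N-methoxy-N,3-dimethylbut-3-enamide (racemic) | CON(C)C(=O)C(CCc1c(I)cc(OC)c(C)c1Cl)C(C)=C | intermediate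
16 | bromomagnesium alkoxide, tetrahedral adduct of 15 and MeMgBr (not isolated) | CON(C)C(C)(O[Mg]Br)C(CCc1c(I)cc(OC)c(C)c1Cl)C(C)=C | intermediate
17 | 3-[2-(2-chloro-6-iodo-4-methoxy-3-methylphenyl)ethyl]-4-methylpent-4-en-2-one (racemic) | CC(=O)C(CCc1c(I)cc(OC)c(C)c1Cl)C(C)=C | intermediate
18 | 3-chloro-1-iodo-5-methoxy-4-methyl-2-[4-methyl-3-(prop-1-en-2-yl)pent-4-en-1-yl]benzene (achiral) | COc1cc(I)c(CCC(C(C)=C)C(C)=C)c(Cl)c1C | intermediate
19 | vinylboronic acid pinacol ester (2-ethenyl-4,4,5,5-tetramethyl-1,3,2-dioxaborolane) | C=CB1OC(C)(C)C(C)(C)O1 | starting material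
20 | cationic neopentylpalladium complex after ring closure, C1 bound to palladium, methyl cis to isopropenyl; the BINAP ligand on palladium is not drawn (not isolated) | COc1cc2c(CC[C@H](C(C)=C)[C@@]2(C)C[Pd+])c(Cl)c1C | intermediate
21 | (1R,2R)-5-chloro-7-methoxy-1,6-dimethyl-1-(prop-2-en-1-yl)-2-(prop-1-en-2-yl)-1,2,3,4-tetrahydronaphthalene (methyl and isopropenyl cis) | COc1cc2c(CC[C@H](C(C)=C)[C@@]2(C)CC=C)c(Cl)c1C | intermediate
22 | {3-[(1R,2R)-5-chloro-7-methoxy-1,6-dimethyl-2-(prop-1-en-2-yl)-1,2,3,4-tetrahydronaphthalen-1-yl]propyl}bis(3-methylbutan-2-yl)borane (not isolated) | COc1cc2c(CC[C@H](C(C)=C)[C@@]2(C)CCCB(C(C)C(C)C)C(C)C(C)C)c(Cl)c1C | intermediate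
23 | 3-[(1R,2R)-5-chloro-7-methoxy-1,6-dimethyl-2-(prop-1-en-2-yl)-1,2,3,4-tetrahydronaphthalen-1-yl]propan-1-ol | COc1cc2c(CC[C@H](C(C)=C)[C@@]2(C)CCCO)c(Cl)c1C | intermediate
24 | 3-[(1R,2R)-5-chloro-7-methoxy-1,6-dimethyl-2-(prop-1-en-2-yl)-1,2,3,4-tetrahydronaphthalen-1-yl]propanal (not isolated) | COc1cc2c(CC[C@H](C(C)=C)[C@@]2(C)CCC=O)c(Cl)c1C | intermediate
25 | 3-[(1R,2R)-5-chloro-7-methoxy-1,6-dimethyl-2-(prop-1-en-2-yl)-1,2,3,4-tetrahydronaphthalen-1-yl]propanoic acid | COc1cc2c(CC[C@H](C(C)=C)[C@@]2(C)CCC(=O)O)c(Cl)c1C | intermediate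
26 | 3-[(1R,2R)-5-chloro-7-hydroxy-1,6-dimethyl-2-(prop-1-en-2-yl)-1,2,3,4-tetrahydronaphthalen-1-yl]propanoic acid | Oc1cc2c(CC[C@H](C(C)=C)[C@@]2(C)CCC(=O)O)c(Cl)c1C | intermediate
27 | 3-[(1R,2R)-5-ethenyl-7-hydroxy-1,6-dimethyl-2-(prop-1-en-2-yl)-1,2,3,4-tetrahydronaphthalen-1-yl]propanoic acid | Oc1cc2c(CC[C@H](C(C)=C)[C@@]2(C)CCC(=O)O)c(C=C)c1C | intermediate
28 | methyl 3-[(1R,2R)-5-ethenyl-7-hydroxy-1,6-dimethyl-2-(prop-1-en-2-yl)-1,2,3,4-tetrahydronaphthalen-1-yl]propanoate | Oc1cc2c(CC[C@H](C(C)=C)[C@@]2(C)CCC(=O)OC)c(C=C)c1C | intermediate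
29 | trigonochinene C, methyl 3-[(1R,2R,4aR)-5-ethenyl-4a-hydroperoxy-1,6-dimethyl-7-oxo-2-(prop-1-en-2-yl)-1,2,3,4,4a,7-hexahydronaphthalen-1-yl]propanoate | C=CC1=C(C)C(=O)C=C2[C@]1(OO)CC[C@H](C(=C)C)[C@@]2(C)CCC(=O)OC | target

## Step count and risks

Total step count: 16. Longest linear sequence: 16 steps (from 1; 12 and 19 are purchased).

Steps most likely to fail:

Step 10. The ligand may discriminate poorly between the two enantiotopic isopropenyl groups. The arylpalladium may also couple with 19 before ring closure, or 20 may transmetalate too slowly and decay by palladation of the neighbouring C11–H bond. The fallback sets out from 18 and returns at 21, and separates ring closure from C1–C2 bond formation. An asymmetric Heck cyclization terminated by borylation (Pd(OAc)2, the appropriate BINAP enantiomer, B2pin2, KOAc, DMA, 80 °C) should give the neopentyl boronate 2-{[(1R,2R)-5-chloro-7-methoxy-1,6-dimethyl-2-(prop-1-en-2-yl)-1,2,3,4-tetrahydronaphthalen-1-yl]methyl}-4,4,5,5-tetramethyl-1,3,2-dioxaborolane F1. The diboron trap cannot act as a Heck acceptor, and without the vinylboronate other chiral ligands can be screened freely. Zweifel olefination of F1 (vinylmagnesium bromide, THF, −78 °C; I2; NaOMe, MeOH) then forms C1–C2 and gives 21.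

Step 16. Oxygen may enter on the wrong face of C8, because the two faces differ only through the C10 quaternary centre and ring B is conformationally mobile. Ene reaction at the isopropenyl group is a lesser drain. The fallback sets out from 28 and returns to 28 as an epimer-recycling loop. The separated C8-epimeric hydroperoxide methyl 3-[(1R,2R,4aS)-5-ethenyl-4a-hydroperoxy-1,6-dimethyl-7-oxo-2-(prop-1-en-2-yl)-1,2,3,4,4a,7-hexahydronaphthalen-1-yl]propanoate F2 is reduced with Me2S to the quinol methyl 3-[(1R,2R,4aS)-5-ethenyl-4a-hydroxy-1,6-dimethyl-7-oxo-2-(prop-1-en-2-yl)-1,2,3,4,4a,7-hexahydronaphthalen-1-yl]propanoate F3. Reductive re-aromatization of F3 with Zn in AcOH should return phenol 28, which is oxygenated again.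

Step 2. Lithiation may occur at C11 under control of the methoxy group instead of at C9, or n-BuLi may attack the C14–Cl bond during the long metalation. The fallback sets out from 3 and returns at 7, using a carboxylate instead of the masked aldehyde as director. Pinnick oxidation of 3 (NaClO2, NaH2PO4, 2-methylbut-2-ene) gives 2-chloro-4-methoxy-3-methylbenzoic acid F4. Lithiation of its lithium salt with s-BuLi and TMEDA in THF at −78 °C should occur at the only free position ortho to the carboxylate, and I2 then gives 2-chloro-6-iodo-4-methoxy-3-methylbenzoic acid F5. Reduction with BH3·THF gives (2-chloro-6-iodo-4-methoxy-3-methylphenyl)methanol F6, and MnO2 in CH2Cl2 oxidizes F6 to 7.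

## Further compounds

F1 | step 10 | 2-{[(1R,2R)-5-chloro-7-methoxy-1,6-dimethyl-2-(prop-1-en-2-yl)-1,2,3,4-tetrahydronaphthalen-1-yl]methyl}-4,4,5,5-tetramethyl-1,3,2-dioxaborolane | COc1cc2c(CC[C@H](C(C)=C)[C@@]2(C)CB3OC(C)(C)C(C)(C)O3)c(Cl)c1C
F2 | step 16 | methyl 3-[(1R,2R,4aS)-5-ethenyl-4a-hydroperoxy-1,6-dimethyl-7-oxo-2-(prop-1-en-2-yl)-1,2,3,4,4a,7-hexahydronaphthalen-1-yl]propanoate | C=CC1=C(C)C(=O)C=C2[C@@]1(OO)CC[C@H](C(=C)C)[C@@]2(C)CCC(=O)OC
F3 | step 16 | methyl 3-[(1R,2R,4aS)-5-ethenyl-4a-hydroxy-1,6-dimethyl-7-oxo-2-(prop-1-en-2-yl)-1,2,3,4,4a,7-hexahydronaphthalen-1-yl]propanoate | C=CC1=C(C)C(=O)C=C2[C@@]1(O)CC[C@H](C(=C)C)[C@@]2(C)CCC(=O)OC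
F4 | step 2 | 2-chloro-4-methoxy-3-methylbenzoic acid | COc1ccc(C(=O)O)c(Cl)c1C
F5 | step 2 | 2-chloro-6-iodo-4-methoxy-3-methylbenzoic acid | COc1cc(I)c(C(=O)O)c(Cl)c1C
F6 | step 2 | (2-chloro-6-iodo-4-methoxy-3-methylphenyl)methanol | COc1cc(I)c(CO)c(Cl)c1C
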